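Whatever happens in the closed flask, the undissolved solid substrate, starting material, target, isomer of the product, third isomer and homo dimer (counted two for one) add up to the charge. The solid substrate is the one charge and so the limiting reagent, and the ledger below is kept in fractions of it.

solid substrate 0.10 M; time 4.0 min

    2 starting material → homo dimer (k1 = 0.26 M⁻¹ s⁻¹)
    starting material ⇌ target (K2 = 1.3, k2 = 0.043 s⁻¹)
    starting material ⇌ isomer of the product (K3 = 2.9, k3 = 6.4 × 10⁻⁴ s⁻¹)
    solid substrate ⇌ starting material, rate k4*(cs4 - [starting material]) while solid is left; crystals form when [starting material] > cs4 (cs4 = 46 mM, k4 = 0.0095 s⁻¹)
    starting material ⇌ third isomer (K5 = 18, k5 = 0.054 s⁻¹)

- percentages count the solid substrate that a species holds: one homo dimer counts as two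
- a step written with two of one species runs at k times the square of its concentration and takes two of it each time
- solid, in amounts per volume of the solution: solid substrate
- at the start none of the solid substrate is in solution
- run time (flask): 4.0 min

* amount of target at 4.0 min, in percent of the solid substrate charged
* the change that raises the amount of target at 4.0 min, in percent of the solid substrate charged most ("none" if none brings more than 2 percentage points) (north / east / none)
* amount of target at 4.0 min, in percent of the solid substrate charged, after east

- north: doubling the dissolution coefficient of step 4, all else as stated
- east: doubling the solubility in step 4, all else as stated

The income comes first. Working into an empty solution, step 4 hands over 105% of the charge by 4.0 min, and this figure, dissolution coefficient times solubility times time over charge, is the delivery ratio.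

The third isomer relaxes against starting material in 0.203 min, far quicker than the run, and it takes up the feed, so my reckoning stands starting material where step 5 passes that feed on, at 8.09% of the charge. Target relaxes in 0.152 min, also quicker than the run, so it stands at 1.3 times starting material, or 10.5%.

Starting material at that level is 17.6% of saturation, which trims the income to 86.4% and leaves 13.6% as solid. The remaining 67.8% goes to third isomer, homo dimer and isomer of the product, and the books close; the half-life of starting material by step 3 alone, forward rate only, is 18 min, longer than the run.

North doubles the dissolution coefficient and east doubles the solubility, and either one doubles the delivery ratio to 210%, so at that pace the charge lasts 1.90 min, less than the run. Target, relaxing in 0.152 min, quicker than the run, should then follow starting material down once the feed ends, so I expect no gain above 2 percentage points, though I put no number on east.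

The forecast gives 11%, best none and 7.1% after east, holding that “Starting material is drained quickly, mostly into the third isomer”.

The simulation gives 10.8%, best none, and 7.16% after east, a change of −3.6 points against −3.3 points for north. This flask holds 10.1% as solid at 4.00 min, so 89.9% has dissolved, and the delivery ratio scaled by the 15.2% of saturation read at 2.00 min gives 89.0%. The same flask read at 1.0 min has a delivery ratio of 26.2%, against 23.9% gone from the solid.

(All constants are assumed; the flask was simulated.)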